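**Retrosynthetic overview**

- The esters come off last (acetylation, Yamaguchi angeloylation) from the 4,5,6-triol. The triol comes from cycloheptenone 18 by reagent-controlled CBS reduction (C-4) and anti-osmylation (C-5, C-6). The C-3 gem-dimethyl group and the 5,6-alkene are put onto the bridged ketone 15.
- Key disconnection C-6–C-7: ketone 15 arises by a radical two-carbon ring expansion (alkoxy-radical β-scission, then 7-endo recombination) of the 2-vinylbicyclo[2.1.1]hexan-2-ol 13. An easier skeleton is built first and rearranged into the bicyclo[4.1.1]octane of the target.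
- Enabling feature: the cyclobutane C-1/C-2/C-7/C-8 is bridged 1,3 (C-2 to C-7) by the chain C-3–C-6 of the seven-membered ring, and C-7 is a fully substituted cyclobutane carbon. With C-4 bonded directly to C-7 the bridge is two carbons short, which is what a rule-of-five crossed [2+2] photocycloaddition gives; a C-4 alkoxy radical then releases the tertiary C-7 radical, which recloses on the vinyl terminus C-6.
- Ring order: temporary dihydropyran (RCM) → cyclobutane and cyclopentane together (crossed [2+2]) → cyclohexenone (aldol condensation; conjugate addition sets C-11) → seven-membered ring (key step).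
- Absolute configuration comes from one catalytic allylboration (C-4 of 4). The temporary acetal ring ties O-4 to C-11, so this centre fixes the sense of the cage before it is erased.

Key step: step 11

Assumption and conventions: 2,4-dimethylfuran is taken as purchasable. Atom locants in the text follow the tricyclo[5.4.0.0^{2,8}]undecane numbering of the target, also for intermediates (C-1, C-2, C-7, C-8 cyclobutane; C-3 CMe2; C-4, C-5, C-6 the three CH–O; C-7 C–CH3; C-9 C=O; C-10 CH2; C-11 CH–CH3). Where a centre is formed as a mixture that is erased later, the SMILES carries no descriptor there.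

**Route**

Step 1
Reactants: 1 2,4-dimethylfuran
Product: 3 (E)-2-methyl-4-oxopent-2-enal, via (Z)-2-methyl-4-oxopent-2-enal 2 (not isolated)
Conditions: dimethyldioxirane, acetone, −20 °C; then I2 (2 mol %), CH2Cl2, 20 °C
Reagents that add atoms: dimethyldioxirane, CC1(C)OO1
Why: Oxidative ring opening of the furan (epoxidation, then opening of the epoxyfuran) gives the cis-ene-dicarbonyl compound, and iodine-catalysed isomerisation converts it to the more stable E isomer; no stereocentre is formed.

Step 2
Reactants: 3 (E)-2-methyl-4-oxopent-2-enal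
Product: 4 (S,E)-5-hydroxy-4-methylocta-3,7-dien-2-one
Conditions: allylboronic acid pinacol ester, (S)-TRIP phosphoric acid (5 mol %, antipode chosen for the S alcohol), toluene, −30 °C; aqueous work-up
Reagents that add atoms: allylboronic acid pinacol ester, C=CCB1OC(C)(C)C(C)(C)O1
Why: Chiral-phosphoric-acid-catalysed allylboration goes through a closed chair transition state at the aldehyde only (the ketone is untouched), and the catalyst sets the S carbinol centre C-4.

Step 3
Reactants: 4 (S,E)-5-hydroxy-4-methylocta-3,7-dien-2-one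
Product: 5 (5S,E)-5-[(1-ethoxyprop-2-en-1-yl)oxy]-4-methylocta-3,7-dien-2-one (both acetal epimers)
Conditions: acrolein diethyl acetal (5 equiv), PPTS (cat.), toluene, 40 °C, reduced pressure
Reagents that add atoms: acrolein diethyl acetal, C=CC(OCC)OCC
Why: Acid-catalysed transacetalisation, driven by removal of ethanol, attaches the acrolein unit as a mixed acetal; C-4 is untouched and the new acetal centre is of no consequence.

Step 4
Reactants: 5 mixed acetal
Product: 6 (E)-4-[(2S)-6-ethoxy-3,6-dihydro-2H-pyran-2-yl]pent-3-en-2-one (both epimers at the acetal carbon)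
Conditions: second-generation Grubbs catalyst RuCl2(=CHPh)(H2IMes)(PCy3) (5 mol %), CH2Cl2, 40 °C
Reagents that add atoms: none
Why: Ring-closing metathesis of the two terminal vinyl groups closes the temporary dihydropyran (the electron-poor trisubstituted enone alkene is inert) and fixes the C-1=C-2 alkene as cis.

Step 5
Reactants: 6 dihydropyranyl enone
Product: 7 cage acetal (bicyclo[2.1.1]hexane with 7-methyl, 8-acetyl and an O-4–CH(OEt)–C-1 bridge; epimers at C-8 and at the acetal carbon)
Conditions: hν (350 nm, Pyrex), degassed MeCN (0.01 M), 20 °C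
Reagents that add atoms: none
Why: Intramolecular crossed [2+2] photocycloaddition of the triplet enone with the ring alkene (a 1,5-diene, rule of five, the topology of the carvone-to-carvonecamphor and citral photocyclisations) forms the bonds C-1–C-7 and C-2–C-8; because O-4 is tied through the acetal carbon to C-1, the single centre C-4 fixes the configuration of C-1, C-2 and C-7.

Step 6
Reactants: 7 cage acetal
Product: 9 9-hydroxy-1-methyltricyclo[4.3.0.0^{2,7}]non-4-en-3-one, via hydroxy keto aldehyde 8 (not isolated)
Conditions: 1 M HCl, THF, 25 °C; then pyrrolidine (0.3 equiv), AcOH (0.3 equiv), toluene, 70 °C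
Reagents that add atoms: none
Why: Acetal hydrolysis frees the aldehyde (C-11) and the C-4 hydroxyl; enamine/iminium catalysis epimerises C-1 and C-8 so that both acyl groups reach the face anti to the C-3–C-4 bridge, where aldol (Mannich-type) condensation of the methyl ketone onto the aldehyde closes the cyclohexenone without the enolate conditions that could open the 1,3-diacylcyclobutane by retro-Michael reaction.

Step 7
Reactants: 9 tricyclic enone alcohol
Product: 10 9-hydroxy-1,5-dimethyltricyclo[4.3.0.0^{2,7}]nonan-3-one
Conditions: MeMgBr (3 equiv), CuI (10 mol %), THF, −40 → 0 °C; aq. NH4Cl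
Reagents that add atoms: methylmagnesium bromide, C[Mg]Br
Why: Copper-catalysed conjugate addition to the bicyclo[3.1.1]heptenone occurs on the enone face anti to C-7, whose methyl group lies over the ring (the other flank, C-2, carries only H), and this sets C-11 as required.

Step 8
Reactants: 10 hydroxy ketone
Product: 11 9-hydroxy-1,5-dimethyltricyclo[4.3.0.0^{2,7}]nonan-3-one ethylene ketal
Conditions: ethylene glycol, PPTS (cat.), benzene, reflux, Dean–Stark trap
Reagents that add atoms: ethylene glycol, OCCO
Why: Acid-catalysed ketalisation with azeotropic removal of water masks the C-9 ketone for the Grignard, enolate and hydride steps that follow.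

Step 9
Reactants: 11 hydroxy ketal
Product: 12 1,5-dimethyltricyclo[4.3.0.0^{2,7}]nonane-3,9-dione 3-(ethylene ketal)
Conditions: Dess–Martin periodinane, NaHCO3, CH2Cl2, 20 °C
Reagents that add atoms: none
Why: Buffered Dess–Martin oxidation of the secondary alcohol gives the bicyclo[2.1.1]hexan-2-one; the neighbouring C-7 is quaternary, so nothing can epimerise.

Step 10
Reactants: 12 ketal ketone
Product: 13 9-ethenyl-9-hydroxy-1,5-dimethyltricyclo[4.3.0.0^{2,7}]nonan-3-one ethylene ketal (both carbinol epimers)
Conditions: CH2=CHMgBr, THF, −40 → 0 °C; aq. NH4Cl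
Reagents that add atoms: vinylmagnesium bromide, C=C[Mg]Br
Why: 1,2-Addition of the vinyl Grignard reagent gives the tertiary allylic alcohol and brings in C-5 and C-6; the configuration of the carbinol centre is irrelevant because C-4 becomes a carbonyl again in step 11.

Step 11
Reactants: 13 vinyl carbinol
Product: 15 7,11-dimethyltricyclo[5.4.0.0^{2,8}]undecane-4,9-dione 9-(ethylene ketal), via ring-opened cyclobutyl radical 14 (not isolated)
Conditions: [Ir(dF(CF3)ppy)2(5,5′-d(CF3)bpy)]PF6 (2 mol %), Bu4N[O2P(OBu)2] (25 mol %), 2,4,6-triisopropylbenzenethiol (10 mol %), PhCF3, blue LEDs, 25 °C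
Reagents that add atoms: none
Why: The excited trivalent iridium photocatalyst and the phosphate base remove an electron and the hydroxyl proton in concert to give the C-4 alkoxy radical, whose β-scission of the C-4–C-7 bond opens the strained bicyclo[2.1.1]hexane, releases the tertiary radical at the cyclobutane carbon C-7 (scission of C-3–C-4 would give a primary radical) and unmasks a vinyl ketone tethered through C-3 to C-2. This nucleophilic radical adds to the terminal enone carbon C-6 (polarity-matched Giese addition; attack at the inner carbon C-5 is mismatched), and the α-keto radical is quenched by hydrogen-atom transfer from the thiol, which the reduced photocatalyst and the phosphoric acid regenerate, so the process is a redox-neutral isomerisation. The closest known reaction type is the photocatalytic n+2 ring expansion of 1-vinylcycloalkanols by alkoxy-radical β-scission and recombination of the alkyl radical with the revealed enone. One ring is closed, the seven-membered ring across the 1,3-positions of the cyclobutane, in the 7-endo-trig mode; the cyclobutane and the six-membered ring are untouched. The new quaternary centre C-7 is controlled by the cage, because the chain anchored on C-2 can reach the radical only from the cyclobutane face that already carries it (the other face is spanned by C-9–C-11), which leaves the methyl group over the six-membered ring as in the target. The step needs site-selective β-scission and endo rather than exo recombination, secured by tertiary versus primary radical stability at equal strain release and by the polarity of the acyl-tethered enone.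

Step 12
Reactants: 15 bridged ketone
Product: 16 7,11-dimethyltricyclo[5.4.0.0^{2,8}]undec-5-ene-4,9-dione 9-(ethylene ketal)
Conditions: IBX, 4-methoxypyridine N-oxide, DMSO, 40 °C
Reagents that add atoms: none
Why: IBX dehydrogenation of the ketone through its enol can only give the C-5=C-6 enone, because unsaturation towards C-3/C-2 would be a bridgehead alkene of the bicyclo[4.1.1]octane and C-7 is quaternary.

Step 13
Reactants: 16 enone
Product: 18 3,3,7,11-tetramethyltricyclo[5.4.0.0^{2,8}]undec-5-ene-4,9-dione 9-(ethylene ketal), via 3-monomethyl enone 17 (not isolated)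
Conditions: LDA, THF, −78 °C, then MeI; repeated in the same flask with LDA, DMPU, MeI, −78 → 0 °C
Reagents that add atoms: iodomethane, CI
Why: Kinetic α′-deprotonation of the enone (only C-3 carries acidic hydrogens, C-7 has none for γ-deprotonation) followed by methylation, twice, installs the gem-dimethyl group, after which C-3 is no longer a stereocentre.

Step 14
Reactants: 18 gem-dimethyl enone
Product: 19 4-hydroxy-3,3,7,11-tetramethyltricyclo[5.4.0.0^{2,8}]undec-5-en-9-one ethylene ketal
Conditions: (S)-2-methyl-CBS-oxazaborolidine (0.2 equiv), BH3·SMe2, THF, −30 °C (catalyst antipode chosen so that hydride adds to the ketone face syn to C-8)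
Reagents that add atoms: none
Why: Corey–Bakshi–Shibata reduction is reagent-controlled (quaternary C-3 against the vinyl carbon C-5), which is needed because the two ketone faces differ only through the remote six-membered ring; hydride delivery syn to C-8 places the hydroxyl towards C-1.

Step 15
Reactants: 19 allylic alcohol
Product: 20 4,5,6-trihydroxy-3,3,7,11-tetramethyltricyclo[5.4.0.0^{2,8}]undecan-9-one ethylene ketal
Conditions: OsO4 (5 mol %), NMO, acetone/H2O, 20 °C
Reagents that add atoms: N-methylmorpholine N-oxide, C[N+]1([O-])CCOCC1; water, O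
Why: Upjohn dihydroxylation is a suprafacial syn addition (O-5 and O-6 cis) and should occur anti to the allylic hydroxyl at C-4 (empirical rule for osmylation of allylic alcohols), giving the 4,5-trans-5,6-cis triol.

Step 16
Reactants: 20 triol
Product: 21 5-O-acetyl derivative of triol 20
Conditions: Ac2O (1.05 equiv), 2,4,6-collidine, CH2Cl2, −30 °C
Reagents that add atoms: acetic anhydride, CC(=O)OC(C)=O
Why: The C-5 hydroxyl is flanked by two CH groups, whereas those at C-4 and C-6 are neopentyl-type (next to C-3 and C-7), so one equivalent of anhydride at low temperature should acetylate O-5 selectively.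

Step 17
Reactants: 21 diol monoacetate
Product: 22 4,6-di-O-angeloyl-5-O-acetyl triol ethylene ketal
Conditions: angelic acid, 2,4,6-trichlorobenzoyl chloride, Et3N, toluene, 20 °C; then 21, DMAP, toluene, 70 °C
Reagents that add atoms: angelic acid, C/C=C(/C)C(=O)O
Why: Yamaguchi esterification through the mixed 2,4,6-trichlorobenzoic anhydride acylates both hindered hydroxyls while keeping the Z geometry of the angelate.

Step 18
Reactants: 22 triester ketal
Product: 23 5-acetoxy-3,3,7,11-tetramethyl-9-oxotricyclo[5.4.0.0^{2,8}]undecane-4,6-diyl bis[(Z)-2-methylbut-2-enoate] (target)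
Conditions: PPTS, acetone/H2O, 45 °C
Reagents that add atoms: water, O
Why: Mild acid-catalysed hydrolysis of the dioxolane liberates the C-9 ketone without touching the three esters or any stereocentre.

**Compound list**

1 | 2,4-dimethylfuran | Cc1cc(C)co1 | starting material
2 | (Z)-2-methyl-4-oxopent-2-enal | CC(=O)/C=C(/C)C=O | intermediate (not isolated)
3 | (E)-2-methyl-4-oxopent-2-enal | CC(=O)/C=C(\C)C=O | intermediate
4 | (S,E)-5-hydroxy-4-methylocta-3,7-dien-2-one | CC(=O)/C=C(\C)[C@@H](O)CC=C | intermediate
5 | (5S,E)-5-[(1-ethoxyprop-2-en-1-yl)oxy]-4-methylocta-3,7-dien-2-one (both acetal epimers) | CC(=O)/C=C(\C)[C@@H](OC(OCC)C=C)CC=C | intermediate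
6 | (E)-4-[(2S)-6-ethoxy-3,6-dihydro-2H-pyran-2-yl]pent-3-en-2-one (both acetal epimers) | CC(=O)/C=C(\C)[C@@H]1CC=CC(OCC)O1 | intermediate
7 | cage acetal: 7-methyl-8-acetylbicyclo[2.1.1]hexane with O-4–CH(OEt)–C-1 bridge (epimers at C-8 and acetal carbon) | CC(=O)C1[C@]2(C)[C@H]3OC(OCC)[C@@H]2[C@@H]1C3 | intermediate
8 | 6-acetyl-2-hydroxy-1-methylbicyclo[2.1.1]hexane-5-carbaldehyde (both acyl groups anti to the two-carbon bridge) | CC(=O)[C@H]1[C@]2(C)[C@@H](O)C[C@H]1[C@@H]2C=O | intermediate (not isolated)
9 | 9-hydroxy-1-methyltricyclo[4.3.0.0^{2,7}]non-4-en-3-one | O=C1C=C[C@@H]2[C@@]3(C)[C@@H](O)C[C@@H]2[C@@H]13 | intermediate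
10 | 9-hydroxy-1,5-dimethyltricyclo[4.3.0.0^{2,7}]nonan-3-one | O=C1C[C@@H](C)[C@@H]2[C@@]3(C)[C@@H](O)C[C@@H]2[C@@H]13 | intermediate
11 | 9-hydroxy-1,5-dimethyltricyclo[4.3.0.0^{2,7}]nonan-3-one ethylene ketal | C14(OCCO4)C[C@@H](C)[C@@H]2[C@@]3(C)[C@@H](O)C[C@@H]2[C@@H]13 | intermediate
12 | 1,5-dimethyltricyclo[4.3.0.0^{2,7}]nonane-3,9-dione 3-(ethylene ketal) | C14(OCCO4)C[C@@H](C)[C@@H]2[C@@]3(C)C(=O)C[C@@H]2[C@@H]13 | intermediate
13 | 9-ethenyl-9-hydroxy-1,5-dimethyltricyclo[4.3.0.0^{2,7}]nonan-3-one ethylene ketal (both carbinol epimers) | C14(OCCO4)C[C@@H](C)[C@@H]2[C@@]3(C)C(O)(C=C)C[C@@H]2[C@@H]13 | intermediate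
14 | ring-opened tertiary cyclobutyl radical carrying the 2-oxobut-3-enyl chain on C-2 | C=CC(=O)C[C@H]1[C@H]2[C](C)[C@@H]1C3(OCCO3)C[C@H]2C | intermediate (not isolated)
15 | 7,11-dimethyltricyclo[5.4.0.0^{2,8}]undecane-4,9-dione 9-(ethylene ketal) | O=C1CC[C@]2(C)[C@@H]3[C@@H]([C@H]2C4(OCCO4)C[C@H]3C)C1 | intermediate
16 | 7,11-dimethyltricyclo[5.4.0.0^{2,8}]undec-5-ene-4,9-dione 9-(ethylene ketal) | O=C1C=C[C@]2(C)[C@@H]3[C@@H]([C@H]2C4(OCCO4)C[C@H]3C)C1 | intermediate
17 | 3,7,11-trimethyltricyclo[5.4.0.0^{2,8}]undec-5-ene-4,9-dione 9-(ethylene ketal) (both C-3 epimers) | O=C1C=C[C@]2(C)[C@@H]3[C@@H]([C@H]2C4(OCCO4)C[C@H]3C)C1C | intermediate (not isolated)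
18 | 3,3,7,11-tetramethyltricyclo[5.4.0.0^{2,8}]undec-5-ene-4,9-dione 9-(ethylene ketal) | O=C1C=C[C@]2(C)[C@@H]3[C@@H]([C@H]2C4(OCCO4)C[C@H]3C)C1(C)C | intermediate
19 | 4-hydroxy-3,3,7,11-tetramethyltricyclo[5.4.0.0^{2,8}]undec-5-en-9-one ethylene ketal | O[C@@H]1C=C[C@]2(C)[C@@H]3[C@@H]([C@H]2C4(OCCO4)C[C@H]3C)C1(C)C | intermediate
20 | 4,5,6-trihydroxy-3,3,7,11-tetramethyltricyclo[5.4.0.0^{2,8}]undecan-9-one ethylene ketal | O[C@@H]1[C@@H](O)[C@@H](O)[C@]2(C)[C@@H]3[C@@H]([C@H]2C4(OCCO4)C[C@H]3C)C1(C)C | intermediate
21 | 5-O-acetyl derivative of triol 20 | O[C@@H]1[C@@H](OC(C)=O)[C@@H](O)[C@]2(C)[C@@H]3[C@@H]([C@H]2C4(OCCO4)C[C@H]3C)C1(C)C | intermediate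
22 | 4,6-di-O-angeloyl-5-O-acetyl triol ethylene ketal | C/C=C(/C)C(=O)O[C@@H]1[C@@H](OC(C)=O)[C@@H](OC(=O)/C(C)=C\C)[C@]2(C)[C@@H]3[C@@H]([C@H]2C4(OCCO4)C[C@H]3C)C1(C)C | intermediate
23 | 5-acetoxy-3,3,7,11-tetramethyl-9-oxotricyclo[5.4.0.0^{2,8}]undecane-4,6-diyl bis[(Z)-2-methylbut-2-enoate] | C/C=C(/C)C(=O)O[C@@H]1[C@@H](OC(C)=O)[C@@H](OC(=O)/C(C)=C\C)[C@]2(C)[C@@H]3[C@@H]([C@H]2C(=O)C[C@H]3C)C1(C)C | target

**Step count**

Total step count: 18. Longest linear sequence: 18 steps.

**Steps most likely to fail**

1. Step 11. The ring-opened C-7 radical may be quenched by hydrogen-atom transfer before it recloses, or may recombine at the inner enone carbon, or thiyl radicals may add to the vinyl ketone. The fallback separates fragmentation from cyclisation. It sets out from 13: hypoiodite (Suárez-type) fragmentation with PhI(OAc)2 and I2 under visible light in cyclohexane should trap the C-7 radical as the tertiary iodide with the free vinyl ketone, the iodo vinyl ketone F1. Slow addition of Bu3SnH and AIBN to F1 at high dilution in benzene at 80 °C should regenerate the radical with only a trace of hydrogen donor present and give, by the same 7-endo Giese cyclisation, ketone 15, where the route continues.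

2. Step 5. The open-chain enone may lose its excitation by E/Z isomerisation or photodeconjugation instead of cycloadding. The fallback moves the chromophore into a ring. It sets out from 4:
   - Acryloyl chloride and Et3N give the acrylate F2.
   - Ring-closing metathesis with the second-generation Grubbs catalyst gives the dihydropyranone F3.
   - Acetone-sensitised irradiation at 300 nm excites the cyclic enoate, which cannot isomerise, and should give the lactone photoadduct F4 by the same crossed [2+2].
   - Ethylene glycol and PPTS convert the acetyl group into the dioxolane F5.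
   - iBu2AlH at −78 °C reduces the lactone to the lactol F6.
   - Aqueous HCl, then pyrrolidine and AcOH as in step 6, remove the dioxolane, epimerise and condense to give 9, where the route continues.

3. Step 17. Double acylation of two neopentyl-type hydroxyls may stall, the acetyl group may migrate from O-5, or the angelate may isomerise to the tiglate under forcing conditions. The fallback introduces the esters one at a time. It sets out from 20:
   - 2,2-Dimethoxypropane and PPTS protect the cis-5,6-diol as the acetonide F7.
   - Yamaguchi angeloylation of the lone C-4 hydroxyl gives F8.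
   - Aqueous AcOH at 50 °C removes the acetonide and the dioxolane to give the diol ketone F9.
   - Selective acetylation of the less hindered C-5 hydroxyl (Ac2O, collidine, −30 °C) gives F10.
   - A second Yamaguchi angeloylation at O-6 gives the target 23.

Further compounds
F1 | step 11 | iodo vinyl ketone (C-7 tertiary iodide, 2-oxobut-3-enyl chain on C-2, C-9 ethylene ketal; either C-7 epimer) | C=CC(=O)C[C@H]1[C@H]2C(C)(I)[C@@H]1C3(OCCO3)C[C@H]2C
F2 | step 5 | (S,E)-5-methyl-6-oxohepta-1,4-dien-4-yl... acrylate of alcohol 4 [(3E,5S)-4-methyl-2-oxoocta-3,7-dien-5-yl prop-2-enoate] | CC(=O)/C=C(\C)[C@@H](OC(=O)C=C)CC=C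
F3 | step 5 | (S)-6-[(E)-4-oxopent-2-en-2-yl]-5,6-dihydro-2H-pyran-2-one | CC(=O)/C=C(\C)[C@@H]1CC=CC(=O)O1
F4 | step 5 | lactone photoadduct (cage of 7 with C=O in place of CH(OEt); C-8 epimers) | CC(=O)C1[C@]2(C)[C@H]3OC(=O)[C@@H]2[C@@H]1C3
F5 | step 5 | lactone photoadduct with the acetyl group as ethylene ketal | CC1(OCCO1)C1[C@]2(C)[C@H]3OC(=O)[C@@H]2[C@@H]1C3
F6 | step 5 | lactol of F5 (both lactol epimers) | CC1(OCCO1)C1[C@]2(C)[C@H]3OC(O)[C@@H]2[C@@H]1C3
F7 | step 17 | 5,6-O-isopropylidene derivative of triol 20 | O[C@@H]1[C@H]2OC(C)(C)O[C@H]2[C@]3(C)[C@@H]4[C@@H]([C@H]3C5(OCCO5)C[C@H]4C)C1(C)C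
F8 | step 17 | 4-O-angeloyl-5,6-O-isopropylidene triol ethylene ketal | C/C=C(/C)C(=O)O[C@@H]1[C@H]2OC(C)(C)O[C@H]2[C@]3(C)[C@@H]4[C@@H]([C@H]3C5(OCCO5)C[C@H]4C)C1(C)C
F9 | step 17 | 4-O-angeloyl-5,6-dihydroxy ketone | C/C=C(/C)C(=O)O[C@@H]1[C@@H](O)[C@@H](O)[C@]2(C)[C@@H]3[C@@H]([C@H]2C(=O)C[C@H]3C)C1(C)C
F10 | step 17 | 4-O-angeloyl-5-O-acetyl-6-hydroxy ketone | C/C=C(/C)C(=O)O[C@@H]1[C@@H](OC(C)=O)[C@@H](O)[C@]2(C)[C@@H]3[C@@H]([C@H]2C(=O)C[C@H]3C)C1(C)C
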